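**Retrosynthetic overview**
1. No ring is formed: both benzene rings are bought intact. The target has no C–C bond outside the rings, so the one strategic bond is the aryl C–O bond between them.
2. Ring B: 2,6-dibromoanisole 1 → para C–H borylation (2) and oxidation → phenol 3 → one ortho-bromination → phenol 4, which carries all three ring-B bromines and a methyl-masked OH.
3. Key disconnection (C–O, reversed polarity): 2,6-dibromo-1,4-benzoquinone 5 is the oxidised, enolonium-type form of 2,6-dibromohydroquinone. Its C3, a nucleophilic carbon at the hydroquinone level, accepts the phenoxide oxygen of 4, joining two normally nucleophilic centres → quinone 6 → hydroquinone 7.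
4. O-Demethylation of 7 → target 8.

Assumption: the target has no stereocentre and no configurationally stable axis, so it is one achiral compound; 1 and 5 are taken as purchased.

**Step 1**
Reactants: 1 2,6-dibromoanisole
Product: 3 3,5-dibromo-4-methoxyphenol, via aryl pinacol boronate 2 (not isolated)
Conditions: [Ir(OMe)(cod)]2 (1.5 mol %), 4,4'-di-tert-butyl-2,2'-bipyridine (3 mol %), HBpin (1.5 equiv), THF, 60 °C; then acetone, aq. KHSO5 (as the triple salt 2KHSO5·KHSO4·K2SO4, 1.1 equiv), rt, 15 min
Reagents that add atoms: pinacolborane, [H]B1OC(C)(C)C(C)(C)O1 (gives the Bpin group of 2); potassium peroxymonosulfate KHSO5, [K+].[O-]S(=O)(=O)OO (gives the phenol oxygen of 3)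
Why: Sterically governed iridium-catalysed aromatic C–H borylation occurs only at C4, the one C–H with no ortho substituent (aryl bromides are tolerated), and KHSO5 oxidation of the C–B bond (boronate-to-phenol oxidation by 1,2-aryl shift) gives the phenol; no stereocentre is formed.

**Step 2**
Reactants: 3 3,5-dibromo-4-methoxyphenol
Product: 4 2,3,5-tribromo-4-methoxyphenol
Conditions: NBS (1.0 equiv), MeCN, 0 °C, dark
Reagents that add atoms: N-bromosuccinimide, O=C1CCC(=O)N1Br
Why: Electrophilic aromatic bromination goes ortho to the free OH (para is blocked by OMe and the two ortho positions are equivalent) and stops at one bromine because the first bromine deactivates the ring; no stereocentre is formed.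

**Step 3**
Reactants: 4 2,3,5-tribromo-4-methoxyphenol; 5 2,6-dibromo-1,4-benzoquinone (2.5 equiv; one equivalent is the electrophile, a second is the in-flask oxidant)
Product: 7 3,5-dibromo-2-(2,3,5-tribromo-4-methoxyphenoxy)benzene-1,4-diol, via aryloxyquinone 6 (not isolated)
Conditions: K2CO3 (0.3 equiv), MeCN, 0 °C to rt, N2, dark; then EtOAc, aq. Na2S2O4, rt
Reagents that add atoms: none
Why: Proposed new method: quinone 5 is the two-electron-oxidised, polarity-reversed form of 2,6-dibromohydroquinone, so its C3 (an enol α-carbon, nucleophilic at the hydroquinone level) is an enolonium-type electrophile; the phenoxide of 4 adds there by oxa-Michael addition (C3 is β to the more electron-poor C1 carbonyl, and hydroxide, amines and thiolates are known to attack the H-bearing carbon of 2,6-dihalo-1,4-benzoquinones rather than displace halide), the adduct aromatises, a second equivalent of 5 oxidises it to the vinylogous-ester quinone 6 (deactivated toward a second addition), and Na2S2O4 reduces 6 to 7; the closest known reaction types are the oxidative addition of hydroxide, amines and thiols to halobenzoquinones and the aryloxylation of chloranil by phenoxides; no stereocentre is formed.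

**Step 4**
Reactants: 7 3,5-dibromo-2-(2,3,5-tribromo-4-methoxyphenoxy)benzene-1,4-diol
Product: 8 3,5-dibromo-2-(2,3,5-tribromo-4-hydroxyphenoxy)benzene-1,4-diol
Conditions: BBr3 (5 equiv), CH2Cl2, −78 °C to rt; then H2O
Reagents that add atoms: none
Why: BBr3 demethylation (Lewis-acid ether cleavage): the methoxy oxygen, twisted out of conjugation by two ortho bromines, binds boron and bromide attacks the methyl carbon by SN2, while the diaryl ether and C–Br bonds are untouched; no stereocentre is formed.

**Compound list**
1 | 2,6-dibromoanisole (1,3-dibromo-2-methoxybenzene) | COc1c(Br)cccc1Br | starting material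
2 | 2-(3,5-dibromo-4-methoxyphenyl)-4,4,5,5-tetramethyl-1,3,2-dioxaborolane | COc1c(Br)cc(cc1Br)B1OC(C)(C)C(C)(C)O1 | intermediate
3 | 3,5-dibromo-4-methoxyphenol | COc1c(Br)cc(O)cc1Br | intermediate
4 | 2,3,5-tribromo-4-methoxyphenol | COc1c(Br)cc(O)c(Br)c1Br | intermediate
5 | 2,6-dibromo-1,4-benzoquinone (2,6-dibromocyclohexa-2,5-diene-1,4-dione) | O=C1C=C(Br)C(=O)C(Br)=C1 | starting material
6 | 2,6-dibromo-3-(2,3,5-tribromo-4-methoxyphenoxy)cyclohexa-2,5-diene-1,4-dione | COc1c(Br)cc(OC2=C(Br)C(=O)C(Br)=CC2=O)c(Br)c1Br | intermediate
7 | 3,5-dibromo-2-(2,3,5-tribromo-4-methoxyphenoxy)benzene-1,4-diol | COc1c(Br)cc(Oc2c(O)cc(Br)c(O)c2Br)c(Br)c1Br | intermediate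
8 | 3,5-dibromo-2-(2,3,5-tribromo-4-hydroxyphenoxy)benzene-1,4-diol (achiral) | Oc1cc(Br)c(O)c(Br)c1Oc1cc(Br)c(O)c(Br)c1Br | target

**Totals**
Total step count: 4. Longest linear sequence: 4 steps (1 → 3 → 4 → 7 → 8).

**Steps most likely to fail, with fallbacks**

Step 3 is the most likely to fail. The hindered, weakly basic phenoxide of 4 may add too slowly, may displace a ring bromine of 5 instead of adding at C3–H, or may add twice. The fallback changes from quinone addition to aryl transfer from a diaryliodonium salt (trivalent iodine), and it sets out from 4. Bought 2-iodo-1,4-dimethoxybenzene is oxidised with mCPBA and TsOH·H2O in MeCN and treated with 1,3,5-trimethoxybenzene to give (2,5-dimethoxyphenyl)(2,4,6-trimethoxyphenyl)iodonium tosylate F1. The potassium phenoxide of 4 (KOtBu, toluene, 80 °C) takes the 2,5-dimethoxyphenyl group from F1, the trimethoxyphenyl group staying on iodine, to give 1,4-dimethoxy-2-(2,3,5-tribromo-4-methoxyphenoxy)benzene F2. BBr3 in CH2Cl2 removes all three methyl groups to give 2-(2,3,5-tribromo-4-hydroxyphenoxy)benzene-1,4-diol F3. Br2 (2.0 equiv) in AcOH at rt, followed by a Na2S2O4 wash, brominates ring A at the two positions ortho to the hydroxyl that is meta to the aryloxy group. One of these positions is also para and the other also ortho to the ether oxygen, so both are doubly activated, while ring B has no free position ortho or para to its hydroxyl. This gives the target, so the fallback comes back to the route at 8.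

Step 2 is the second risk: over-bromination to the tetrabromophenol, or a mixture with unreacted 3 that is hard to separate. The fallback changes from electrophilic substitution to conjugate addition of bromide to a quinone, and it sets out from 5. HBr (48% aq.) in AcOH at rt adds 1,4 to 5, bromide entering at an H-bearing ring carbon, to give 2,3,6-tribromobenzene-1,4-diol F4 with no possibility of over-bromination. TMSCHN2 (1.0 equiv, toluene/MeOH, 0 °C) then methylates mainly the more acidic hydroxyl, the one flanked by two bromines, because proton transfer to the diazoalkane is fastest from the stronger acid. Chromatography removes the isomeric ether. The product is 4, where the fallback rejoins the route.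

Step 1 is the third risk: the iridium catalyst may insert into a C–Br bond or stall on this hindered, electron-poor arene. The fallback uses classical electrophilic substitution and diazonium hydrolysis in place of C–H borylation, and it sets out from 1. HNO3 in AcOH/H2SO4 at 0 °C nitrates para to the methoxy group to give 1,3-dibromo-2-methoxy-5-nitrobenzene F5. Fe and NH4Cl in EtOH/H2O at 70 °C reduce it, without loss of bromine, to 3,5-dibromo-4-methoxyaniline F6. NaNO2 in aqueous H2SO4 at 0 °C gives 3,5-dibromo-4-methoxybenzenediazonium hydrogen sulfate F7, which is hydrolysed without isolation (Cu2O, Cu(NO3)2, H2O, rt) to 3, where the fallback rejoins the route.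

**Further compounds**
F1 | step 3 | (2,5-dimethoxyphenyl)(2,4,6-trimethoxyphenyl)iodonium tosylate | COc1ccc(OC)c(c1)[I+]c1c(OC)cc(OC)cc1OC.Cc1ccc(cc1)S(=O)(=O)[O-]
F2 | step 3 | 1,4-dimethoxy-2-(2,3,5-tribromo-4-methoxyphenoxy)benzene | COc1ccc(OC)c(c1)Oc1cc(Br)c(OC)c(Br)c1Br
F3 | step 3 | 2-(2,3,5-tribromo-4-hydroxyphenoxy)benzene-1,4-diol | Oc1ccc(O)c(c1)Oc1cc(Br)c(O)c(Br)c1Br
F4 | step 2 | 2,3,6-tribromobenzene-1,4-diol | Oc1cc(Br)c(O)c(Br)c1Br
F5 | step 1 | 1,3-dibromo-2-methoxy-5-nitrobenzene | COc1c(Br)cc(cc1Br)[N+](=O)[O-]
F6 | step 1 | 3,5-dibromo-4-methoxyaniline | COc1c(Br)cc(N)cc1Br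
F7 | step 1 | 3,5-dibromo-4-methoxybenzenediazonium hydrogen sulfate | COc1c(Br)cc(cc1Br)[N+]#N.OS(=O)(=O)[O-]
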